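(The runs were generated by integration with made-up constants, noise included.)

I was asked when the flask holds most open intermediate, how much it holds then, and when it first reaches the asked level.

- when, up to 8.0 min, the flask holds most open intermediate
- the amount of open intermediate, in percent of the starting material charged, at that time
- the first time at which open intermediate reaches 15 %, in the same percent, in min

| setting | violet | flask |
|---|---|---|
| starting material | 21 mM | 21 mM |
| partner | 0.80 equiv | 0.800 equiv |
| remark | the very flask that is asked about, followed so far |  |
| time |  | 8.0 min |

violet run (percent of the starting material charged)

| time / min | open intermediate / % | target / % |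
|---|---|---|
| 0.167 | 23.8 | 1.4 |
| 0.333 | 30.6 | 7.4 |
| 0.500 | 30.6 | 12.6 |
| 1.00 | 18.9 | 23.8 |
| 2.00 | 4.4 | 31.6 |
| 3.00 | 0.6 | 31.8 |

(readings scatter by 0.5 percentage points)

- the numbers in the tables scatter by 0.5 percentage points (one standard deviation)

The violet run had the same charge as the flask, so I read it first, and two of its numbers seemed not to fit. It carried 0.80 equiv of partner, yet its target stopped at 31.8 %, when the open intermediate had fallen to 0.6 %.

I cleared this up by supposing that the whole charge passes through the open intermediate. With the open intermediate still there set aside, the violet run then sent 67.6 % of it elsewhere, more than went to target. I called target over that share the branch ratio, a selectivity factor, and read it as 0.470. I supposed that target takes partner and the rest does not, so I expected this ratio to move with the partner charged.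

I read the peak of the flask as lying between 0.333 min and 0.500 min, where the violet run read 30.6 % twice. The forecast said “the peak lies near the midpoint” and gave 31.5 % at 0.41 min, with the asked level first reached at 0.085 min.

The flask gave 31.0 % at 0.390 min and reached the level at 0.0857 min.

    open intermediate → side product (k = 0.0240 s⁻¹)
    open intermediate + second intermediate → target (k = 1.90 L mol⁻¹ s⁻¹)
    starting material → open intermediate (k = 0.0350 s⁻¹)
    partner → second intermediate (k = 0.140 s⁻¹)
    target ⇌ isomer of the product (K = 0.420, k = 0.190 s⁻¹)

At 8.00 min the flask held 32.3 % target, with 54.1 % side product and 13.6 % isomer of the product making up the rest. Scaled to the neighbour flask with 0.320 equiv of partner, the branch ratio became 0.188, a target share of 15.8 %. That neighbour flask ended with 16.0 % target.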